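The ratio to watch is nucleophile charged per electrophile coupled to target. With the impurity's whole charge booked as electrophile lost to it, the last violet reading gives this ratio as 2.37, a figure that carries the scatter of that reading.

| flask | electrophile | nucleophile | protic impurity | remark | time |
|---|---|---|---|---|---|
| violet | 0.16 M | 0.55 equiv | 0.032 M | run made earlier |  |
| green | 0.16 M | 2.7 equiv | 0.032 M | run made earlier |  |
| gamma | 0.16 M | 0.950 equiv | 0.0320 M |  | 2.5 h |
| delta | 0.16 M | 1.90 equiv | 0.0320 M |  | 2.5 h |
| eta | 0.16 M | 3.80 equiv | 0.0320 M |  | 2.5 h |

- violet (time / min: electrophile / %, target / %): 5.00: 91.2, 6.6; 15.0: 78.4, 12.4; 25.0: 70.9, 13.0; 40.0: 63.6, 13.7; 60.0: 59.8, 11.2; 80.0: 56.8, 8.4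
- green (time / min: electrophile / %, target / %): 5.00: 67.1, 28.7; 15.0: 36.6, 47.2; 25.0: 21.4, 49.5; 40.0: 12.0, 42.8; 60.0: 6.0, 33.1; 80.0: 1.9, 25.8

(each reading ± 0.5 percentage points)

* part of the electrophile that has reacted at the end, gamma
* part of the electrophile that has reacted at the end, delta
* part of the electrophile that has reacted at the end, eta
* what raising the equivalents of nucleophile from its lowest to its highest value here does to the part of the electrophile that has reacted (changes below 5 percentage points count as none) (it rises / it falls / no change)



The booking is our assumption: by 5.00 min the violet electrophile has lost 2.2 percentage points more than the target has gained, which fits a second fork open to an electrophile molecule, though onward loss of target fits it too.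

Why does violet slow down? Its electrophile loses ground at 0.0852 of its opening pace while 56.8 % still stands, whereas green, with more nucleophile, is down to 1.9 %. So we read violet as short of nucleophile, with each coupling costing about two nucleophile although we cannot yet say what takes the second.

What does that mean for gamma? Half the equivalents plus impurity over electrophile give 67.5 %, the stall level: the part of the electrophile reacted once nucleophile, at two per coupling, and impurity, at one per electrophile, are used up. Violet's level is 47.5 %, and it has reached 43.2 % and is still creeping. We therefore put gamma just under its level. Delta's level is 115 % and eta's 210 %, both above the whole charge, so we expect both near completion and a rising trend.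

The forecast gives 72 %, 97 % and 99.9 %, and says it rises, holding that “nucleophile is also lost slowly”; its gamma stands above our level.

The flask gives 65.8 %, 94.7 % and >99.9 %: it rises, by 34 points.

    electrophile + nucleophile → acid set free + target (k = 0.198 L mol⁻¹ min⁻¹)
    nucleophile + acid set free ⇌ protonated nucleophile, settled at all times (K = 3440 L mol⁻¹)
    electrophile + protic impurity → quenched substrate (k = 0.194 L mol⁻¹ min⁻¹)
    target ⇌ isomer of the product (K = 0.599, k = 0.00665 min⁻¹)
    target → over-reaction product (k = 0.0165 min⁻¹)

Gamma ends 1.7 points under its stall level, with nucleophile, the limiting reagent, at 2.5 % of its charge against 34 % for electrophile. Eta, whose level lies above the whole charge, has 0 % electrophile left, and two nucleophile per coupling predict 50.4 % of its nucleophile remaining, against 50 % found. In gamma at 2.50 h, protonated nucleophile outweighs acid set free 13.0 to one, but at 25.0 h that ratio is 2.13 and the electrophile reacted has passed the level, at 76.3 %.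

The numbers in the tables were computed with constants of no real substance, and the scatter is random.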